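Ring A (C4–C5–C6–O6–C4′) with its C7 branch is Cyrene in disguise: C4′ is the ketone carbon, C4 and C5 its α- and β-carbons, C6 the bridgehead CH–O and C7 the CH2O group. Everything rests on excising the acetal carbon from a Cyrene ketone that already carries ring B spiro at C4. One Baeyer–Villiger oxidation inserts oxygen between C4′ and the acetal carbon, closes γ-lactone ring A onto O6 and leaves the lost carbon as a C7 formate, without touching the four stereocentres. The precursor is this spiro ketone with O1 on the exo face, the C2 and C3 hydroxyls as triethylsilyl ethers and the C3 carboxyl as a tert-butyl ester.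

Key step: step 6

Remark (numbering and assumption): ring B is O1–C1(=O)–C2–C3(C3′)–C4, ring A is C4–C5–C6–O6–C4′(=O) and the chain is C7–C16; Cyrene locants carry the suffix cy (O8cy becomes O6, O6cy ends in the formate); Cyrene is taken as the (1S,5R) enantiomer from cellulose and mCPBA as the commercial water-wet solid.

Step 1
Reactants: 1 Cyrene; 2 di-tert-butyl oxalate
Product: 3 3-(tert-butoxyoxalyl)Cyrene as its hydrogen-bonded Z-enol
Conditions: LiHMDS (2.2 equiv), THF, −78 °C; then 2, −78 → 0 °C; AcOH quench
Reagents that add atoms: none
Why: Crossed Claisen condensation: Cyrene has one enolisable position (C3cy, the future C4), the oxalate cannot enolise, and deprotonation of the 1,3-dicarbonyl product by the second equivalent of base drives the acylation to completion; no stereocentre is set because C4 is trigonal in the enol.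

Step 2
Reactants: 3 3-(tert-butoxyoxalyl)Cyrene
Product: 4 exo-3-acetoxy-3-(tert-butoxyoxalyl)Cyrene
Conditions: Pb(OAc)4 (1.1 equiv), toluene, rt; used without chromatography
Reagents that add atoms: lead tetraacetate CC(=O)O[Pb](OC(C)=O)(OC(C)=O)OC(C)=O
Why: α-Acetoxylation of a 2-substituted 1,3-dicarbonyl by lead(IV), in which acetate is passed from the lead enolate to the tertiary carbon (SN2 inversion is impossible there), sets C4 by delivery to the exo face, since the endo face of C3cy lies under the O6cy–C7 anhydro bridge; the oxalyl carbon is thereby pushed endo, which is the trans C4–O1/C7 relation of ring A.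

Step 3
Reactants: 4 exo-3-acetoxy-3-(tert-butoxyoxalyl)Cyrene
Product: 5 spiro β-hydroxy lactone (ring B closed; C2 still CH2)
Conditions: MgBr2·OEt2 (1.5 equiv), THF, −78 °C; then LiHMDS (1.1 equiv), −78 °C; AcOH quench at −78 °C
Reagents that add atoms: none
Why: Lactonising acetate aldol of an α-acyloxy ketone (the five-membered closure known from butenolide syntheses): the acetate methyl is the only acidic C–H, the freely rotating α-keto ester carbonyl C3 is more electrophilic than the bridged ring ketone, the tert-butyl ester resists Dieckmann attack, and C3 is set by the magnesium chelate that holds the C3 and C4′ carbonyl oxygens syn, so that the O1-tethered enolate adds on the O1 side and leaves the C3 oxygen cis to C4′ and the ester cis to C5.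

Step 4
Reactants: 5 spiro β-hydroxy lactone
Product: 6 spiro trans-diol lactone
Conditions: LiHMDS (2.5 equiv), THF, −78 °C; trans-2-(phenylsulfonyl)-3-phenyloxaziridine (1.5 equiv), −78 °C; AcOH quench at −78 °C
Reagents that add atoms: trans-2-(phenylsulfonyl)-3-phenyloxaziridine O=S(=O)(c1ccccc1)N1OC1c1ccccc1
Why: Davis hydroxylation of a β-oxido lactone enolate (Fráter–Seebach-type dianion): C2 carries the only enolisable hydrogens, the alkoxide cannot be eliminated, and the oxidant should enter anti to the lithium-bound C3 oxygen, which sets C2 with its hydroxyl trans to the C3 oxygen and cis to the ester.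

Step 5
Reactants: 6 spiro trans-diol lactone
Product: 7 bis(triethylsilyl) ether of the spiro ketone (key-step precursor)
Conditions: TESOTf (3 equiv), 2,6-lutidine (4 equiv), CH2Cl2, −78 → 0 °C
Reagents that add atoms: triethylsilyl triflate CC[Si](CC)(CC)OS(=O)(=O)C(F)(F)F
Why: Silylation with a silyl triflate and 2,6-lutidine is strong enough for the hindered tertiary C3 hydroxyl as well as the C2 hydroxyl, the ketone has no enolisable hydrogen and so cannot form a silyl enol ether, and no stereocentre is touched.

Step 6
Reactants: 7 bis(triethylsilyl) ether of the spiro ketone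
Product: 9 C7 formate of the bis-TES spiro bis-lactone tert-butyl ester, via seven-membered acyloxy orthoformate 8 (not isolated)
Conditions: mCPBA (77 %, water-wet, 2.5 equiv), CH2Cl2, 0 °C → rt
Reagents that add atoms: meta-chloroperoxybenzoic acid OOC(=O)c1cccc(Cl)c1
Why: The peracid adds to the only ketone (C4′) and, in the Criegee adduct, the acetal carbon migrates with retention because its two oxygen lone pairs stabilise the electron-deficient migrating terminus, whereas the quaternary C4 is deactivated by its acyloxy oxygen and the carbonyl-bearing C3; this gives the ring-expanded acyloxy orthoformate 8. Compound 8 is an acylal of formic acid: acid-assisted ionisation to the 1,3-dioxolan-2-ylium ion, capture at the formyl carbon by the water of the peracid and collapse of the hemiorthoformate free the C6 oxygen, which acylates itself on C4′, and because formyl groups shift between the vicinal oxygens while only the C6 oxygen can close a five-membered lactone, the excised carbon ends as the formate on the C7 oxygen. The closest known reaction is the Baeyer–Villiger oxidation of Cyrene and levoglucosenone to the formate of the γ-hydroxymethyl lactone, here applied to an α-quaternary, spiro-substituted congener. Ring A closes by 5-exo-trig attack of O6 on the C4′ acyl carbon. No stereocentre is created, and C4 and C6 keep their configuration because neither the C4–C4′ bond nor the C6–O6 bond is ever broken. The step needs migration of the acetal carbon in preference to C4, secured by the two acetal oxygens against the electron-poor C4, and chemoselectivity for the ketone, secured because lactones, ester and silyl ethers are inert to the peracid and the terminal alkene is only introduced afterwards.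

Step 7
Reactants: 9 C7 formate of the bis-TES spiro bis-lactone tert-butyl ester
Product: 10 C7 primary alcohol
Conditions: KHCO3 (0.2 equiv), MeOH, 0 °C
Reagents that add atoms: none
Why: Base-catalysed transesterification removes the formate, which is methanolysed far faster than the two γ-lactones, the tert-butyl ester and the silyl ethers, and the freed C7 hydroxyl has no driving force to expand ring A to a δ-lactone; no stereocentre is touched.

Step 8
Reactants: 10 C7 primary alcohol
Product: 11 C7 triflate
Conditions: Tf2O (1.2 equiv), 2,6-lutidine (1.5 equiv), CH2Cl2, −78 °C; cold aqueous work-up, used at once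
Reagents that add atoms: triflic anhydride O=S(=O)(OS(=O)(=O)C(F)(F)F)C(F)(F)F
Why: O-Sulfonylation of the only free hydroxyl, a primary one, at low temperature gives the leaving group needed for a coupling that runs below −30 °C; no stereocentre is touched.

Step 9
Reactants: 11 C7 triflate; 12 9-bromonon-1-ene
Product: 14 bis-TES tert-butyl ester of the target, via non-8-en-1-ylmagnesium bromide 13 (not isolated)
Conditions: 12, Mg, THF, rt; then 11, CuBr·SMe2 (10 mol%), Et2O/THF, −78 → −30 °C
Reagents that add atoms: none
Why: Copper-catalysed sp3–sp3 coupling of a primary triflate with a Grignard reagent (Kotsuki coupling, the triflate version of the cuprate displacement long used on sulfonates of γ-hydroxymethyl-γ-butyrolactone) should outrun addition to the lactones and the tert-butyl ester at low temperature, and it forms C7–C8 without touching C6.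

Step 10
Reactants: 14 bis-TES tert-butyl ester of the target
Product: 15 CNP0281847.1
Conditions: TFA/CH2Cl2/H2O (9:9:2), 0 °C → rt
Reagents that add atoms: none
Why: Acidolysis cleaves the tert-butyl ester (alkyl–oxygen fission to isobutene) and both triethylsilyl ethers in one operation, while the γ-lactones and the terminal alkene tolerate trifluoroacetic acid at room temperature, so that no base ever opens the lactones; no stereocentre is touched.

Compound list
1 | Cyrene, (1S,5R)-6,8-dioxabicyclo[3.2.1]octan-4-one | O=C1CC[C@H]2CO[C@@H]1O2 | starting material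
2 | di-tert-butyl oxalate | CC(C)(C)OC(=O)C(=O)OC(C)(C)C | starting material
3 | tert-butyl (Z)-2-hydroxy-2-[(1S,5R)-4-oxo-6,8-dioxabicyclo[3.2.1]octan-3-ylidene]acetate, the enol form of 3-(tert-butoxyoxalyl)Cyrene | O=C1/C(=C(\O)C(=O)OC(C)(C)C)C[C@H]2CO[C@@H]1O2 | intermediate
4 | tert-butyl 2-[(1S,3R,5R)-3-acetoxy-4-oxo-6,8-dioxabicyclo[3.2.1]octan-3-yl]-2-oxoacetate; acetoxy exo (anti to the O6cy–C7 bridge), oxalyl endo | O1C[C@@H]3C[C@@](C(=O)C(=O)OC(C)(C)C)(OC(C)=O)C(=O)[C@H]1O3 | intermediate
5 | spiro β-hydroxy lactone: ring B O1–C1(=O)–C2H2–C3(OH)(CO2tBu)–C4 spiro at C3cy of Cyrene; O1 exo, C3–OH cis to C4′ and ester cis to C5 on ring B | O1C[C@@H]3C[C@@]2(OC(=O)C[C@]2(O)C(=O)OC(C)(C)C)C(=O)[C@H]1O3 | intermediate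
6 | spiro trans-diol lactone: as 5 with a C2 hydroxyl trans to the C3 hydroxyl and cis to the ester | O1C[C@@H]3C[C@@]2(OC(=O)[C@H](O)[C@]2(O)C(=O)OC(C)(C)C)C(=O)[C@H]1O3 | intermediate
7 | 2,3-bis(triethylsilyl) ether of 6, the key-step precursor | O1C[C@@H]3C[C@@]2(OC(=O)[C@H](O[Si](CC)(CC)CC)[C@]2(O[Si](CC)(CC)CC)C(=O)OC(C)(C)C)C(=O)[C@H]1O3 | intermediate
8 | seven-membered acyloxy orthoformate: 7 with oxygen inserted between C4′ and the acetal carbon, configuration of the acetal carbon retained | O1C[C@@H]3C[C@@]2(OC(=O)[C@H](O[Si](CC)(CC)CC)[C@]2(O[Si](CC)(CC)CC)C(=O)OC(C)(C)C)C(=O)O[C@H]1O3 | intermediate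
9 | spiro bis-lactone with C7 formyloxymethyl on C6, 2,3-bis-TES ether, C3 tert-butyl ester (C4–O1 trans to C7 on ring A) | O=COC[C@@H]1C[C@@]2(OC(=O)[C@H](O[Si](CC)(CC)CC)[C@]2(O[Si](CC)(CC)CC)C(=O)OC(C)(C)C)C(=O)O1 | intermediate
10 | as 9 with C7 hydroxymethyl | OC[C@@H]1C[C@@]2(OC(=O)[C@H](O[Si](CC)(CC)CC)[C@]2(O[Si](CC)(CC)CC)C(=O)OC(C)(C)C)C(=O)O1 | intermediate
11 | as 9 with C7 trifluoromethanesulfonyloxymethyl | O=S(=O)(OC[C@@H]1C[C@@]2(OC(=O)[C@H](O[Si](CC)(CC)CC)[C@]2(O[Si](CC)(CC)CC)C(=O)OC(C)(C)C)C(=O)O1)C(F)(F)F | intermediate
12 | 9-bromonon-1-ene | C=CCCCCCCCBr | starting material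
13 | non-8-en-1-ylmagnesium bromide | C=CCCCCCCC[Mg]Br | intermediate
14 | 2,3-bis(triethylsilyl) ether tert-butyl ester of the target (dec-9-enyl on C6) | C=CCCCCCCCC[C@@H]1C[C@@]2(OC(=O)[C@H](O[Si](CC)(CC)CC)[C@]2(O[Si](CC)(CC)CC)C(=O)OC(C)(C)C)C(=O)O1 | intermediate
15 | CNP0281847.1, (3R,4R,5S,8R)-8-(dec-9-en-1-yl)-3,4-dihydroxy-2,6-dioxo-1,7-dioxaspiro[4.4]nonane-4-carboxylic acid | C=CCCCCCCCC[C@@H]1C[C@@]2(OC(=O)[C@H](O)[C@]2(O)C(=O)O)C(=O)O1 | target

Total step count: 10.
Longest linear sequence: 10 steps (1 → 15); the Grignard reagent 13 is made and consumed within step 9.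

Steps most likely to fail

Step 6 (Baeyer–Villiger excision). What may go wrong: addition of the peracid to C4′ may be too slow, because the carbonyl sits between a quaternary carbon and a bridgehead and the C3 silyl ether folds over it. The acidic oxidant may also strip silyl groups, or the acylal 8 may not collapse cleanly. Fallback: change the order of oxidation and protection. Set out from 6 and oxidise the unprotected diol with mCPBA in CH2Cl2; the free C3 hydroxyl hydrogen-bonds to C4′, activates it and removes the steric shield. The reaction should pass through the unprotected acyloxy orthoformate F6 to the diol formate F7. Silylation of F7 with TESOTf and 2,6-lutidine, which a formate tolerates, rejoins the route at 9.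

Step 3 (aldol lactonisation). What may go wrong: the enolate may add to the ring ketone C4′ instead of C3, the addition may run without chelation and take the other face of C3, or the amide base may fragment the tricarbonyl (retro-Claisen). Fallback: replace the amide-base aldol by a Reformatsky closure. Set out from 3 and hydroxylate the enol on the exo face with dimethyldioxirane in acetone at −20 °C to the tertiary alcohol F1. Acylate F1 with bromoacetyl bromide and 2,6-lutidine to the bromoacetate F2. Close ring B with activated zinc in THF at 0 °C; the neutral zinc enolate is generated without base and is held by the same 1,3-dicarbonyl chelate. This comes back to the route at 5.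

Step 4 (C2 hydroxylation). What may go wrong: poor facial selectivity, with the oxidant entering syn to the C3 oxygen, or retro-aldol cleavage of C3–C4 from the alkoxide if the dianion is warmed. Fallback: set the C2 configuration by SN2 inversion instead of by facial control. Set out from 5 and take the hydroxylation product with the wrong face, the cis-diol F3. Convert its secondary C2 hydroxyl (the tertiary one is inert) with Tf2O and pyridine at −40 °C into the triflate F4. Displace the triflate with tetrabutylammonium nitrite in DMF at rt (Lattrell–Dax inversion); SN2 at an α-lactone carbon next to a quaternary centre has its model in pantolactone triflate. The inverted nitrite ester F5 hydrolyses on aqueous work-up and returns the route to 6.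

Further compounds
F1 | step 3 | tert-butyl 2-[(1S,3R,5R)-3-hydroxy-4-oxo-6,8-dioxabicyclo[3.2.1]octan-3-yl]-2-oxoacetate (hydroxyl exo) | O1C[C@@H]3C[C@@](C(=O)C(=O)OC(C)(C)C)(O)C(=O)[C@H]1O3
F2 | step 3 | bromoacetate of F1 (bromoacetoxy exo) | O1C[C@@H]3C[C@@](C(=O)C(=O)OC(C)(C)C)(OC(=O)CBr)C(=O)[C@H]1O3
F3 | step 4 | C2 epimer of 6 (cis-diol; C2 hydroxyl cis to the C3 hydroxyl) | O1C[C@@H]3C[C@@]2(OC(=O)[C@@H](O)[C@]2(O)C(=O)OC(C)(C)C)C(=O)[C@H]1O3
F4 | step 4 | C2 triflate of F3 | O1C[C@@H]3C[C@@]2(OC(=O)[C@@H](OS(=O)(=O)C(F)(F)F)[C@]2(O)C(=O)OC(C)(C)C)C(=O)[C@H]1O3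
F5 | step 4 | C2 nitrite ester with inverted C2 (configuration of 6) | O1C[C@@H]3C[C@@]2(OC(=O)[C@H](ON=O)[C@]2(O)C(=O)OC(C)(C)C)C(=O)[C@H]1O3
F6 | step 6 | seven-membered acyloxy orthoformate from 6 (free diol analogue of 8) | O1C[C@@H]3C[C@@]2(OC(=O)[C@H](O)[C@]2(O)C(=O)OC(C)(C)C)C(=O)O[C@H]1O3
F7 | step 6 | diol formate: spiro bis-lactone tert-butyl ester with C7 formyloxymethyl and free C2 and C3 hydroxyls | O=COC[C@@H]1C[C@@]2(OC(=O)[C@H](O)[C@]2(O)C(=O)OC(C)(C)C)C(=O)O1
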